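The six-membered carbocycle is numbered C1 = quaternary CCH3, C3 = CBr, C4 and C6 = CHCl. Everything rests on removing H–Br from this ring: the tertiary C3–Br is cis to the C4–Cl, so Br and the C4 hydrogen are anti. That is the signature of radical-chain trans addition of HBr to a C3=C4 chloroalkene, which forges the C3–Br bond and both remaining stereocentres in one operation. The precursor is a 1-chloro-2-(chloromethyl)cyclohexene in which C1 (CH3, CH2OH) and the C6 chloride are already set by an enantioselective Diels–Alder reaction of a Z-chloroenal; the chlorovinyl group is made last from the CH2OH group.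

Key step: step 8

Remark on numbering: in all ring compounds C1 is the quaternary carbon bearing the methyl group, C2 the neighbouring CH2, C3 and C4 the carbons that end as CBr(CH2Cl) and CHCl, C5 the second CH2 and C6 the CHCl next to C1; names and descriptors use these locants.

Remark on the chemistry (assumption): the (3aS) antipode of the oxazaborolidinium catalyst in step 4 is assumed, from the formyl C–H···O coordination model with an s-trans enal, to give (1S,6S)-8; the mirror-image catalyst would be used if the sense of induction proves to be the opposite.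

Step 1
Reactants: 1 prop-2-yn-1-ol (propargyl alcohol); 2 methylmagnesium bromide
Product: 4 (Z)-3-chloro-2-methylprop-2-en-1-ol, via cyclic alkenylmagnesium alkoxide 3 (not isolated)
Conditions: MeMgBr (2.5 equiv), CuI (10 mol%), THF/Et2O, −10 °C → rt; then N-chlorosuccinimide, −40 → 0 °C; aq NH4Cl
Reagents that add atoms: methylmagnesium bromide 2, C[Mg]Br; N-chlorosuccinimide, O=C1CCC(=O)N1Cl
Why: Copper-catalysed anti-carbomagnesiation of the magnesium propargyl alkoxide puts the methyl group on C2 and magnesium on C3 inside a five-membered chelate (Mg cis to CH2O), and electrophilic chlorination of the alkenyl–magnesium bond with retention fixes the Z geometry (Cl cis to CH2OH).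

Step 2
Reactants: 4 (Z)-3-chloro-2-methylprop-2-en-1-ol
Product: 5 (Z)-3-chloro-2-methylprop-2-enal
Conditions: activated MnO2, CH2Cl2, 0 °C → rt, dark; filtered and used at once as a cold solution
Reagents that add atoms: none
Why: Allylic oxidation with MnO2 is neutral and selective for the allylic alcohol, so the volatile enal should form without acid- or base-promoted Z to E leakage (Cl stays cis to CHO).

Step 3
Reactants: 6 but-3-en-2-one (methyl vinyl ketone)
Product: 7 2-(triisopropylsilyloxy)buta-1,3-diene
Conditions: TIPSOTf, Et3N, Et2O, 0 °C → rt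
Reagents that add atoms: triisopropylsilyl triflate, CC(C)[Si](OS(=O)(=O)C(F)(F)F)(C(C)C)C(C)C
Why: Silyl enol ether formation by soft enolisation of the enone gives the cross-conjugated 2-silyloxydiene, and the bulky silyl group makes it robust enough for Lewis acid catalysis.

Step 4
Reactants: 5 (Z)-3-chloro-2-methylprop-2-enal; 7 2-(triisopropylsilyloxy)buta-1,3-diene
Product: 8 (1S,6S)-6-chloro-1-methyl-4-(triisopropylsilyloxy)cyclohex-3-ene-1-carbaldehyde
Conditions: (3aS)-1-(2-methylphenyl)-3,3-diphenyltetrahydro-1H,3H-pyrrolo[1,2-c][1,3,2]oxazaborole protonated with HNTf2 (20 mol%), CH2Cl2, −78 → −40 °C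
Reagents that add atoms: none
Why: Chiral-Lewis-acid-catalysed Diels–Alder reaction in which the 2-silyloxy donor bonds its CH2 terminus to the chlorine-bearing β-carbon (para adduct, silyloxy on C4), suprafacial addition turns the Z geometry into the cis C1–CHO/C6–Cl relationship, and the catalyst-shielded enal face sets the absolute configuration (1S,6S).

Step 5
Reactants: 8 (1S,6S)-6-chloro-1-methyl-4-(triisopropylsilyloxy)cyclohex-3-ene-1-carbaldehyde; 9 N,N-dimethylformamide
Product: 12 (1S,6S)-4,6-dichloro-1-methylcyclohex-3-ene-1,3-dicarbaldehyde, via enaminone 10 (not isolated), via chloroiminium salt 11 (not isolated)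
Conditions: POCl3 (3 equiv), DMF (5 equiv), CH2Cl2, 0 → 40 °C; then aq NaOAc, 0 °C
Reagents that add atoms: N,N-dimethylformamide 9, CN(C)C=O; phosphorus oxychloride, O=P(Cl)(Cl)Cl; water, O
Why: Vilsmeier–Haack–Arnold chloroformylation, in which the chloroiminium ion attacks C3 of the regiodefined silyl enol ether, the enaminone is O-activated so that chloride replaces the C4 oxygen, and hydrolysis gives the β-chloroenal; no stereocentre is touched, the non-enolisable C1 aldehyde is inert, and the acidic medium avoids E1cB loss of the C6 chloride.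

Step 6
Reactants: 12 (1S,6S)-4,6-dichloro-1-methylcyclohex-3-ene-1,3-dicarbaldehyde
Product: 13 (1S,6S)-4,6-dichloro-1,3-bis(hydroxymethyl)-1-methylcyclohex-3-ene
Conditions: NaBH4, CeCl3·7H2O, MeOH, −40 → 0 °C
Reagents that add atoms: none
Why: Luche reduction delivers hydride 1,2 to both aldehydes, so the β-chloroenal gives the allylic alcohol without conjugate addition–elimination at the vinylic chloride, and the stereocentres are untouched.

Step 7
Reactants: 13 (1S,6S)-4,6-dichloro-1,3-bis(hydroxymethyl)-1-methylcyclohex-3-ene
Product: 14 [(1S,6S)-4,6-dichloro-3-(chloromethyl)-1-methylcyclohex-3-en-1-yl]methanol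
Conditions: N-chlorosuccinimide, Me2S, CH2Cl2, −20 → 0 °C, no base
Reagents that add atoms: N-chlorosuccinimide, O=C1CCC(=O)N1Cl
Why: Corey–Kim allylic chlorination, in which the sulfonium reagent activates hydroxyl groups but only the primary allylic oxygen is displaced by chloride (SN2), the neopentyl centre being inert to substitution and returning the free alcohol on work-up.

Step 8
Reactants: 14 [(1S,6S)-4,6-dichloro-3-(chloromethyl)-1-methylcyclohex-3-en-1-yl]methanol
Product: 15 [(1S,3R,4R,6S)-3-bromo-4,6-dichloro-3-(chloromethyl)-1-methylcyclohexyl]methanol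
Conditions: HBr (anhydrous, large excess), hν (254 nm), pentane/CH2Cl2, −78 °C
Reagents that add atoms: hydrogen bromide, Br
Why: Proposed new method: radical-chain hydrobromination in which a bromine atom adds reversibly to C3, the alkene carbon remote from chlorine, and the chlorine-stabilised, bromine-bridged C4 radical takes hydrogen from HBr on the face opposite bromine, regenerating the chain carrier. The closest known reaction type is the radical-chain trans addition of HBr to 1-chlorocyclohexene, which gives cis-1-bromo-2-chlorocyclohexane; new here are the tetrasubstituted alkene and its allylic chloride. No ring is closed. C3 and C4 are created together by the trans-diaxial addition (Br axial on C3, H axial on C4, hence Br cis to the C4 chlorine), and their sense relative to C1 and C6 is controlled by the half-chair with C6–Cl pseudo-equatorial, in which bromine sits on the face of the C1 CH2OH group and hydrogen arrives past axial hydrogens only, whereas the opposite mode needs C6–Cl and the C1 methyl group axial and sends HBr past that axial chlorine. The step needs bromine on C3 and not on C4, which the C4 chlorine secures because attack at C3 gives the α-chloro radical and a normal tertiary C–Br bond while attack at C4 gives a weak geminal bromochloride and is reversed; the large excess of HBr at −78 °C lets hydrogen transfer outrun loss of the allylic chlorine atom and keeps ionic Markovnikov addition negligible.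

Step 9
Reactants: 15 [(1S,3R,4R,6S)-3-bromo-4,6-dichloro-3-(chloromethyl)-1-methylcyclohexyl]methanol
Product: 16 (1S,3R,4R,6S)-3-bromo-4,6-dichloro-3-(chloromethyl)-1-methylcyclohexane-1-carbaldehyde
Conditions: Dess–Martin periodinane, NaHCO3, CH2Cl2, 0 °C → rt
Reagents that add atoms: none
Why: Dess–Martin oxidation converts the hindered neopentyl alcohol into the non-enolisable aldehyde under buffered, near-neutral conditions that should not provoke dehydrobromination of the axial tertiary bromide.

Step 10
Reactants: 16 (1S,3R,4R,6S)-3-bromo-4,6-dichloro-3-(chloromethyl)-1-methylcyclohexane-1-carbaldehyde; 17 chloroform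
Product: 18 (1S,3R,4R,6S)-3-bromo-4,6-dichloro-3-(chloromethyl)-1-[(E)-2-chloroethenyl]-1-methylcyclohexane (target)
Conditions: CrCl2 (6 equiv), CHCl3 (2 equiv), THF, 65 °C, shortest possible time
Reagents that add atoms: chloroform 17, ClC(Cl)Cl
Why: Takai–Utimoto chloro-olefination, in which the geminal dichromium carbenoid from chloroform adds to the aldehyde and eliminates to the E-chloroalkene, while CrCl2 in THF without donor additives is expected to spare the alkyl halides because the gauche C3–Br/C4–Cl pair lacks the anti arrangement that accelerates reductive elimination.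

Compound list
1 | prop-2-yn-1-ol (propargyl alcohol) | C#CCO | starting material
2 | methylmagnesium bromide | C[Mg]Br | starting material
3 | 4-methyl-2,5-dihydro-1,2-oxamagnesole (cyclic alkenylmagnesium alkoxide; Mg bonded to the vinylic CH and to the alkoxide oxygen) | CC1=C[Mg]OC1 | intermediate
4 | (Z)-3-chloro-2-methylprop-2-en-1-ol (Cl cis to CH2OH) | OC/C(C)=C\Cl | intermediate
5 | (Z)-3-chloro-2-methylprop-2-enal (Cl cis to CHO) | O=C/C(C)=C\Cl | intermediate
6 | but-3-en-2-one (methyl vinyl ketone) | CC(=O)C=C | starting material
7 | 2-(triisopropylsilyloxy)buta-1,3-diene | C=CC(=C)O[Si](C(C)C)(C(C)C)C(C)C | intermediate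
8 | (1S,6S)-6-chloro-1-methyl-4-(triisopropylsilyloxy)cyclohex-3-ene-1-carbaldehyde (Cl cis to CHO) | C[C@@]1(C=O)CC=C(O[Si](C(C)C)(C(C)C)C(C)C)C[C@@H]1Cl | intermediate
9 | N,N-dimethylformamide | CN(C)C=O | starting material
10 | (1S,6S)-6-chloro-3-[(E)-(dimethylamino)methylidene]-1-methyl-4-oxocyclohexane-1-carbaldehyde (enaminone) | C[C@@]1(C=O)C/C(=C\N(C)C)C(=O)C[C@@H]1Cl | intermediate
11 | {[(1S,6S)-4,6-dichloro-1-formyl-1-methylcyclohex-3-en-3-yl]methylidene}dimethylammonium chloride (chloroiminium salt) | C[C@@]1(C=O)CC(C=[N+](C)C)=C(Cl)C[C@@H]1Cl.[Cl-] | intermediate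
12 | (1S,6S)-4,6-dichloro-1-methylcyclohex-3-ene-1,3-dicarbaldehyde | C[C@@]1(C=O)CC(C=O)=C(Cl)C[C@@H]1Cl | intermediate
13 | (1S,6S)-4,6-dichloro-1,3-bis(hydroxymethyl)-1-methylcyclohex-3-ene | C[C@@]1(CO)CC(CO)=C(Cl)C[C@@H]1Cl | intermediate
14 | [(1S,6S)-4,6-dichloro-3-(chloromethyl)-1-methylcyclohex-3-en-1-yl]methanol | C[C@@]1(CO)CC(CCl)=C(Cl)C[C@@H]1Cl | intermediate
15 | [(1S,3R,4R,6S)-3-bromo-4,6-dichloro-3-(chloromethyl)-1-methylcyclohexyl]methanol (Br, C4–Cl, C6–Cl and CH2OH on one face) | C[C@@]1(CO)C[C@@](Br)(CCl)[C@H](Cl)C[C@@H]1Cl | intermediate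
16 | (1S,3R,4R,6S)-3-bromo-4,6-dichloro-3-(chloromethyl)-1-methylcyclohexane-1-carbaldehyde | C[C@@]1(C=O)C[C@@](Br)(CCl)[C@H](Cl)C[C@@H]1Cl | intermediate
17 | chloroform | ClC(Cl)Cl | starting material
18 | (1S,3R,4R,6S)-3-bromo-4,6-dichloro-3-(chloromethyl)-1-[(E)-2-chloroethenyl]-1-methylcyclohexane, by lowest locants (1R,2R,4S,5S)-1-bromo-2,4-dichloro-5-[(E)-2-chloroethenyl]-1-(chloromethyl)-5-methylcyclohexane | C[C@@]1(/C=C/Cl)C[C@@](Br)(CCl)[C@H](Cl)C[C@@H]1Cl | target

Total step count: 10. Longest linear sequence: 9 steps (steps 1, 2 and 4 to 10, from propargyl alcohol).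

Steps most likely to fail

Step 8 (proposed new method). What may go wrong: bromine-atom attack at C4 followed by expulsion of the allylic chlorine atom, hydrogen delivery on the wrong ring face, or ionic Markovnikov addition overtaking the chain. The fallback uses known chemistry, sets out from 8 and comes back at 15. It installs the C4 chloride by SN2 displacement before any bromine is present, and then makes the tertiary bromide by radical-chain hydrobromination of an exocyclic 1-chloroalkene, the simple haloalkene class for which bromine is known to add to the carbon remote from the halogen. Thus 8 is formylated at C3 with one equivalent of the chloroiminium reagent and hydrolysed with dilute acid to (1S,6S)-6-chloro-3-[(Z)-hydroxymethylidene]-1-methyl-4-oxocyclohexane-1-carbaldehyde F1. Oxalyl chloride turns the enol into (1S,6S)-6-chloro-3-[(E)-chloromethylidene]-1-methyl-4-oxocyclohexane-1-carbaldehyde F2. CBS reduction (BH3·SMe2 with 1-methyl-3,3-diphenyltetrahydro-1H,3H-pyrrolo[1,2-c][1,3,2]oxazaborole, antipode chosen to deliver hydride to the ring face that carries C6–Cl; the aldehyde is reduced as well) gives (1S,4S,6S)-6-chloro-3-[(E)-chloromethylidene]-1-(hydroxymethyl)-1-methylcyclohexan-4-ol F3. Corey–Kim chlorination replaces the secondary allylic hydroxyl with inversion and leaves the neopentyl alcohol, giving [(1S,4R,6S)-4,6-dichloro-3-[(E)-chloromethylidene]-1-methylcyclohexyl]methanol F4. HBr, hν, −78 °C then puts bromine on C3 and hydrogen on the exocyclic carbon, the reversible bromine-atom addition favouring the adduct with axial bromine and equatorial CH2Cl, to arrive at 15.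

Step 10. What may go wrong: single-electron reduction of the tertiary C3 bromide by divalent chromium, with loss of the neighbouring chloride, during the slow olefination of the hindered axial aldehyde. The fallback sets out from 16 and comes back at 18. Ohira–Bestmann homologation (dimethyl (1-diazo-2-oxopropyl)phosphonate, K2CO3, MeOH, 0 °C) gives (1S,3R,4R,6S)-3-bromo-4,6-dichloro-3-(chloromethyl)-1-ethynyl-1-methylcyclohexane F5. Hydrozirconation with Cp2Zr(H)Cl in CH2Cl2 gives the (E)-alkenylzirconocene chloride F6, which is used in the flask. N-Chlorosuccinimide then replaces zirconium by chlorine with retention and gives the E-chloroalkene 18 without any reducing metal.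

Step 4. What may go wrong: slow turnover and weak facial discrimination, because the chlorine cis to the formyl group points toward the catalyst in the usual binding mode, and Lewis-acid-promoted Z to E leakage of the dienophile. The fallback sets out from 5 and 7 and comes back at 8. Cycloaddition without a chiral catalyst (toluene, 80 °C, or Me2AlCl, CH2Cl2, −78 °C) should give 8 together with its mirror image (1R,6R)-6-chloro-1-methyl-4-(triisopropylsilyloxy)cyclohex-3-ene-1-carbaldehyde F7. The two enantiomers are separated by preparative chromatography on a chiral stationary phase, so resolution replaces asymmetric catalysis and only (1S,6S)-8 is carried on.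

Further compounds
F1 | step 8 | (1S,6S)-6-chloro-3-[(Z)-hydroxymethylidene]-1-methyl-4-oxocyclohexane-1-carbaldehyde | C[C@@]1(C=O)C/C(=C/O)C(=O)C[C@@H]1Cl
F2 | step 8 | (1S,6S)-6-chloro-3-[(E)-chloromethylidene]-1-methyl-4-oxocyclohexane-1-carbaldehyde | C[C@@]1(C=O)C/C(=C\Cl)C(=O)C[C@@H]1Cl
F3 | step 8 | (1S,4S,6S)-6-chloro-3-[(E)-chloromethylidene]-1-(hydroxymethyl)-1-methylcyclohexan-4-ol | C[C@@]1(CO)C/C(=C\Cl)[C@@H](O)C[C@@H]1Cl
F4 | step 8 | [(1S,4R,6S)-4,6-dichloro-3-[(E)-chloromethylidene]-1-methylcyclohexyl]methanol | C[C@@]1(CO)C/C(=C\Cl)[C@H](Cl)C[C@@H]1Cl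
F5 | step 10 | (1S,3R,4R,6S)-3-bromo-4,6-dichloro-3-(chloromethyl)-1-ethynyl-1-methylcyclohexane | C[C@@]1(C#C)C[C@@](Br)(CCl)[C@H](Cl)C[C@@H]1Cl
F6 | step 10 | chloridobis(cyclopentadienyl){(E)-2-[(1S,3R,4R,6S)-3-bromo-4,6-dichloro-3-(chloromethyl)-1-methylcyclohexyl]ethenyl}zirconium | C[C@@]1(/C=C/[Zr](Cl)(C2C=CC=C2)C2C=CC=C2)C[C@@](Br)(CCl)[C@H](Cl)C[C@@H]1Cl
F7 | step 4 | (1R,6R)-6-chloro-1-methyl-4-(triisopropylsilyloxy)cyclohex-3-ene-1-carbaldehyde | C[C@]1(C=O)CC=C(O[Si](C(C)C)(C(C)C)C(C)C)C[C@H]1Cl
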